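Ring A is treated as a disguised cyclohexanone. In ring A the methoxy carbon (carbon 1) and the bridge carbon (carbon 6) are adjacent, and the bromines sit on carbons 2 and 4, ortho and para to the carbon 1 oxygen; a 2-aryloxycyclohexanone therefore maps onto it exactly. The precursor is racemic ketone 6, made by O-alkylating the pre-brominated ring B phenol with 2-chlorocyclohexanone, so no aryl–oxygen coupling is required. In a single operation, bromine dehydrogenates the saturated ring to the ring A phenol and, guided by that new hydroxyl, places both ring A bromines. O-Methylation and removal of the isopropyl group from the ring B oxygen then give the target.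

Key step: step 3

Remark on the chemistry: the target has no stereocentre; ketone 6 is racemic (one enantiomer is drawn) and its only stereocentre disappears in step 3. Ring A is numbered from its methoxy carbon (carbon 1, C–OMe; carbons 2 and 4, C–Br; carbon 6, C–O bridge). Ring B is numbered from its bridge carbon (carbon 1, bridge; carbon 2, C–OH; carbons 4 and 6, C–Br).

Step 1
Reactants: 1 2-(propan-2-yloxy)phenol; 2 bromine
Product: 4 2,4-dibromo-6-(propan-2-yloxy)phenol, via 2-bromo-6-(propan-2-yloxy)phenol 3 (not isolated)
Conditions: tBuNH2 (4.4 equiv), Br2 (2.1 equiv), toluene, −70 °C → rt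
Reagents that add atoms: bromine (compound 2), BrBr
Why: Amine-mediated electrophilic bromination of a phenol: N-bromo-tert-butylamine formed in situ brominates the hydrogen-bonded ammonium phenoxide, whose oxygen outranks the isopropoxy group, so the first bromine should enter ortho to the hydroxyl (3) and the second para to it, while the carbon para to the ether oxygen, where free bromine in acid could compete, should stay untouched.

Step 2
Reactants: 4 2,4-dibromo-6-(propan-2-yloxy)phenol; 5 2-chlorocyclohexan-1-one (racemic)
Product: 6 2-[2,4-dibromo-6-(propan-2-yloxy)phenoxy]cyclohexan-1-one (racemic)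
Conditions: K2CO3 (2.0 equiv), KI (0.1 equiv), DMF, 70 °C
Reagents that add atoms: 2-chlorocyclohexan-1-one (compound 5), O=C1CCCCC1Cl
Why: Williamson-type SN2 displacement of the carbonyl-activated α-chloride by the potassium phenoxide (iodide catalysis), the standard entry to 2-aryloxycyclohexanones; the new stereocentre forms as the racemate and is of no consequence.

Step 3
Reactants: 6 2-[2,4-dibromo-6-(propan-2-yloxy)phenoxy]cyclohexan-1-one; 2 bromine
Product: 8 2,4-dibromo-6-[2,4-dibromo-6-(propan-2-yloxy)phenoxy]phenol, via 2-aryloxyphenol 7 (not isolated)
Conditions: Br2 (2.1 equiv), NaOAc (6.5 equiv), AcOH, rt → 70 °C; then Br2 (2.0 equiv), rt; aq. NaHSO3 quench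
Reagents that add atoms: bromine (compound 2), BrBr
Why: Enolisation of 6 in acetic acid, α-bromination at both α-carbons and two acetate-assisted losses of HBr lead through the enone to a cyclohexadienone that tautomerises irreversibly to phenol 7; this is the known halogenative aromatisation of cyclohexanones and cyclohexenones with Br2 or CuBr2. The aryloxy group is kept because it sits on an α-carbon, which simply becomes the sp2 bridge carbon (carbon 6 of ring A), and is never β to the carbonyl, from where it could leave by conjugate elimination. The second portion of bromine then substitutes the new phenol, the most electron-rich arene present, at carbon 4 (para) and carbon 2 (ortho) of ring A by electrophilic aromatic substitution, carbon 6 being occupied; a bromoketone that carried two bromines on the methylene α-carbon before eliminating would arrive with the carbon 2 bromine already in place and converges on 8. No ring is closed and no stereocentre is formed, the only stereocentre of 6 being erased. The selectivity required is substitution at carbons 2 and 4 of ring A only, against carbon 3 of ring A (para to the bridge oxygen) and the two open carbons of ring B (ortho and para to the isopropoxy group): it is secured because the hydroxyl, not an ether oxygen, is by far the strongest director present, because ring B is deactivated and crowded by its two bromines, and because the bromine for ring substitution is added cold only after aromatisation. NaOAc takes up the six equivalents of HBr, which protects the isopropyl ether, and the NaHSO3 quench returns any 4-bromocyclohexadienone formed by excess bromine to the phenol.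

Step 4
Reactants: 8 2,4-dibromo-6-[2,4-dibromo-6-(propan-2-yloxy)phenoxy]phenol
Product: 9 1,5-dibromo-3-[2,4-dibromo-6-(propan-2-yloxy)phenoxy]-2-methoxybenzene
Conditions: MeI (1.5 equiv), K2CO3 (2.0 equiv), DMF, rt
Reagents that add atoms: iodomethane, CI
Why: Williamson O-methylation (SN2) of the acidic, bromine-flanked phenoxide with the smallest available electrophile; the isopropyl ether, the diaryl ether and the aryl bromides are inert to carbonate.

Step 5
Reactants: 9 1,5-dibromo-3-[2,4-dibromo-6-(propan-2-yloxy)phenoxy]-2-methoxybenzene
Product: 11 3,5-dibromo-2-(3,5-dibromo-2-methoxyphenoxy)phenol, via aryloxydichloroborane 10 (not isolated)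
Conditions: BCl3 (1 M in CH2Cl2, 2.5 equiv), CH2Cl2, −78 → 0 °C; then H2O
Reagents that add atoms: none
Why: Lewis-acid dealkylation of a secondary alkyl aryl ether: BCl3 binds the ether oxygen and the isopropyl–oxygen bond ionises (SN1-like, chloride capture gives 2-chloropropane) at temperatures where the methyl–oxygen bond, breakable only by slow SN2 attack, and the diaryl ether should survive, and water then hydrolyses aryloxydichloroborane 10.

Compound list
1 | 2-(propan-2-yloxy)phenol | CC(C)Oc1ccccc1O | starting material
2 | bromine | BrBr | starting material
3 | 2-bromo-6-(propan-2-yloxy)phenol | CC(C)Oc1cccc(Br)c1O | intermediate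
4 | 2,4-dibromo-6-(propan-2-yloxy)phenol | CC(C)Oc1cc(Br)cc(Br)c1O | intermediate
5 | 2-chlorocyclohexan-1-one (racemic) | O=C1CCCCC1Cl | starting material
6 | 2-[2,4-dibromo-6-(propan-2-yloxy)phenoxy]cyclohexan-1-one (racemic; the 2S enantiomer is drawn) | O=C1CCCC[C@@H]1Oc1c(OC(C)C)cc(Br)cc1Br | intermediate
7 | 2-[2,4-dibromo-6-(propan-2-yloxy)phenoxy]phenol | Oc1ccccc1Oc1c(OC(C)C)cc(Br)cc1Br | intermediate
8 | 2,4-dibromo-6-[2,4-dibromo-6-(propan-2-yloxy)phenoxy]phenol | Oc1c(Br)cc(Br)cc1Oc1c(OC(C)C)cc(Br)cc1Br | intermediate
9 | 1,5-dibromo-3-[2,4-dibromo-6-(propan-2-yloxy)phenoxy]-2-methoxybenzene | COc1c(Br)cc(Br)cc1Oc1c(OC(C)C)cc(Br)cc1Br | intermediate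
10 | [3,5-dibromo-2-(3,5-dibromo-2-methoxyphenoxy)phenoxy]dichloroborane | COc1c(Br)cc(Br)cc1Oc1c(OB(Cl)Cl)cc(Br)cc1Br | intermediate
11 | 3,5-dibromo-2-(3,5-dibromo-2-methoxyphenoxy)phenol | COc1c(Br)cc(Br)cc1Oc1c(O)cc(Br)cc1Br | target

Total step count: 5. Longest linear sequence: 5 steps (1 → 4 → 6 → 8 → 9 → 11).

Steps most likely to fail

Step 3 (key step). The ring may lose its aryloxy group by solvolysis while bromine and aryloxy share one carbon, the sequence may stall at bromoketones that do not eliminate, or bromine may leak to carbon 3 of ring A or onto ring B while aromatisation is still under way. The fallback sets out from phenol 4 and comes back at 8, bringing ring A in already aromatic. The phenoxide of 4 displaces fluoride from commercial 2-fluorobenzaldehyde by SNAr (K2CO3, DMF, 120 °C) to give 2-[2,4-dibromo-6-(propan-2-yloxy)phenoxy]benzaldehyde F1. Baeyer–Villiger oxidation with mCPBA (CH2Cl2, rt), in which the oxygen-substituted aryl group migrates, gives 2-[2,4-dibromo-6-(propan-2-yloxy)phenoxy]phenyl formate F2. Methanolysis (K2CO3, MeOH, rt) releases phenol 7, this time isolated. Phenol 7 is then brominated ortho and para to its hydroxyl under the amine-mediated conditions of step 1 (Br2 2.05 equiv, tBuNH2, toluene, −70 °C → rt) to give 8, so that only two equivalents of bromine ever meet the diaryl ether.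

Step 2. A hindered, weakly nucleophilic phenoxide may attack the secondary carbon so slowly that base-induced self-condensation or dehydrochlorination of the chloroketone consumes the electrophile first. The fallback sets out from 4 and comes back at 6. The phenoxide opens commercial cyclohexene oxide by anti SN2 attack (Cs2CO3, DMF, 110 °C) to give racemic trans-2-[2,4-dibromo-6-(propan-2-yloxy)phenoxy]cyclohexan-1-ol F3. The secondary alcohol is oxidised to 6 with Dess–Martin periodinane (CH2Cl2, rt) or under Swern conditions.

Step 1. The second bromine may leak to the carbon para to the isopropoxy group, or a third bromine may be taken up. The fallback sets out from bromine 2 and comes back at 4, fixing the bromine pattern before the isopropyl group exists. Commercial salicylaldehyde is dibrominated with 2 (2.1 equiv, NaOAc, AcOH, rt), hydroxyl and formyl groups directing to the same carbons, to give 3,5-dibromo-2-hydroxybenzaldehyde F4. Dakin oxidation (H2O2, NaOH, H2O, rt) passes through 3,5-dibromo-2-hydroxyphenyl formate F5, hydrolysed in the same flask, to 3,5-dibromobenzene-1,2-diol F6. The dianion of F6 (NaH 2.2 equiv, DMSO) is alkylated with 2-bromopropane (1.1 equiv) at its more basic and less hindered oxygen, the one not flanked by bromine, which gives 4.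

Further compounds
F1 | step 3 | 2-[2,4-dibromo-6-(propan-2-yloxy)phenoxy]benzaldehyde | O=Cc1ccccc1Oc1c(OC(C)C)cc(Br)cc1Br
F2 | step 3 | 2-[2,4-dibromo-6-(propan-2-yloxy)phenoxy]phenyl formate | O=COc1ccccc1Oc1c(OC(C)C)cc(Br)cc1Br
F3 | step 2 | trans-2-[2,4-dibromo-6-(propan-2-yloxy)phenoxy]cyclohexan-1-ol (racemic; the 1S,2S enantiomer is drawn) | O[C@H]1CCCC[C@@H]1Oc1c(OC(C)C)cc(Br)cc1Br
F4 | step 1 | 3,5-dibromo-2-hydroxybenzaldehyde | O=Cc1cc(Br)cc(Br)c1O
F5 | step 1 | 3,5-dibromo-2-hydroxyphenyl formate | O=COc1cc(Br)cc(Br)c1O
F6 | step 1 | 3,5-dibromobenzene-1,2-diol | Oc1cc(Br)cc(Br)c1O
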